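**Retrosynthetic overview** (ring A = quinone ring, B = para-phenylene, C = phenol-bearing ring, D = meta-phenylene)

- Marchantinquinone ⇐ hydroquinone (Ag2O) ⇐ macrocyclic tribenzyl ether (H2, Pd/C) ⇐ the same macrocycle with a nitro group on C4 of ring D (removed by Zn/AcOH, then NaNO2/H3PO2).
- The strategy rests on the ether oxygen between C2 of ring A and C3 of ring D. On ring A it lies between the C1 oxygen and the C3 ethano bridge (most hindered linkage), whereas ring D is otherwise bare, so C4 of ring D can carry an erasable nitro group. Key disconnection: this O–C3(ring D) bond, formed by SNAr of the ring A phenoxide on a 3-fluoro-4-nitrophenyl terminus. It closes the 18-membered ring and is the only ring-forming step; the four benzene rings come from the starting materials.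
- Seco phenol ⇐ ring D attached last by hydroboration/B-alkyl Suzuki coupling of a ring C styrene with 4-bromo-2-fluoro-1-nitrobenzene; the ring A phenol comes from the aryl bromide by Br/Li exchange–borylation–oxidation and is MOM-masked meanwhile.
- A–B ethano bridge ⇐ Wittig/diimide union of a ring A phosphonium salt (bromohydroquinone: benzylation, ortho-lithiation/formylation) with the B–O–C aldehyde (SNAr of the acetal-protected ring C phenol on 4-fluorobenzaldehyde).

Key step: step 14

Remarks: the target has no stereocentre and the macrocycle is taken as conformationally mobile, so no stereocontrol is required. The alkene formed in step 7 is an E/Z mixture that is reduced in step 8; it is written without geometry. 4-Bromo-2-fluoro-1-nitrobenzene is taken as commercial.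

**Route**

Step 1
Reactants: 1 bromohydroquinone
Product: 2 1,4-bis(benzyloxy)-2-bromobenzene
Conditions: BnBr, K2CO3, DMF, 60 °C, under N2
Reagents that add atoms: benzyl bromide, BrCc1ccccc1
Why: Williamson ether synthesis; both phenoxides are alkylated by SN2 on benzyl bromide and the aryl bromide is inert.

Step 2
Reactants: 2 1,4-bis(benzyloxy)-2-bromobenzene
Product: 4 3,6-bis(benzyloxy)-2-bromobenzaldehyde, via [2,5-bis(benzyloxy)-6-bromophenyl]lithium 3 (not isolated)
Conditions: LDA, THF, −78 °C; DMF, −78 → −40 °C; aq. NH4Cl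
Reagents that add atoms: N,N-dimethylformamide, CN(C)C=O
Why: Directed ortho-metalation; LDA removes the most acidic ring proton, the one flanked by Br and OBn (as in the 3-bromoanisole to 2-bromo-6-methoxybenzaldehyde conversion), the alkoxy-stabilised aryllithium persists at −78 °C, and DMF formylates it.

Step 3
Reactants: 4 3,6-bis(benzyloxy)-2-bromobenzaldehyde
Product: 5 [3,6-bis(benzyloxy)-2-bromophenyl]methanol
Conditions: NaBH4, MeOH/THF, 0 °C
Reagents that add atoms: none
Why: Borohydride reduction of an aromatic aldehyde; aryl bromide and benzyl ethers are untouched.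

Step 4
Reactants: 5 [3,6-bis(benzyloxy)-2-bromophenyl]methanol
Product: 6 [3,6-bis(benzyloxy)-2-bromobenzyl]triphenylphosphonium bromide
Conditions: Ph3P·HBr, MeCN, reflux
Reagents that add atoms: triphenylphosphine hydrobromide, [Br-].[PH+](c1ccccc1)(c1ccccc1)c1ccccc1
Why: Direct phosphonium salt formation from an electron-rich benzylic alcohol; HBr ionises the alcohol (ortho-alkoxy-stabilised benzylic cation/bromide) and triphenylphosphine captures it.

Step 5
Reactants: 7 4-(benzyloxy)-3-hydroxybenzaldehyde
Product: 8 2-(benzyloxy)-5-(1,3-dioxolan-2-yl)phenol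
Conditions: ethylene glycol, p-TsOH (cat.), toluene, Dean–Stark reflux
Reagents that add atoms: ethylene glycol, OCCO
Why: Acid-catalysed acetalisation with azeotropic removal of water; it masks the ring C aldehyde so that only the ring B aldehyde is free for the first Wittig reaction.

Step 6
Reactants: 8 2-(benzyloxy)-5-(1,3-dioxolan-2-yl)phenol; 9 4-fluorobenzaldehyde
Product: 10 4-[2-(benzyloxy)-5-(1,3-dioxolan-2-yl)phenoxy]benzaldehyde
Conditions: K2CO3, DMF, 130 °C
Reagents that add atoms: none
Why: SNAr of the phenoxide on the fluoride activated by the para-formyl group; the dioxolane is stable to hot carbonate.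

Step 7
Reactants: 6 [3,6-bis(benzyloxy)-2-bromobenzyl]triphenylphosphonium bromide; 10 4-[2-(benzyloxy)-5-(1,3-dioxolan-2-yl)phenoxy]benzaldehyde
Product: 12 2-[4-(benzyloxy)-3-(4-{2-[3,6-bis(benzyloxy)-2-bromophenyl]ethenyl}phenoxy)phenyl]-1,3-dioxolane (E/Z mixture), via [3,6-bis(benzyloxy)-2-bromobenzylidene]triphenylphosphorane 11 (not isolated)
Conditions: K2CO3, 18-crown-6 (cat.), CH2Cl2, reflux
Reagents that add atoms: none
Why: Wittig olefination of a semi-stabilised benzylic ylide with an aromatic aldehyde under solid–liquid carbonate conditions; the basic medium preserves the acetal and the alkene geometry is irrelevant.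

Step 8
Reactants: 12 the stilbene from step 7
Product: 13 2-[4-(benzyloxy)-3-(4-{2-[3,6-bis(benzyloxy)-2-bromophenyl]ethyl}phenoxy)phenyl]-1,3-dioxolane
Conditions: 2-nitrobenzenesulfonohydrazide (NBSH, excess, in portions), Et3N, CH2Cl2, rt
Reagents that add atoms: none
Why: Diimide reduction; concerted syn transfer of two hydrogens to the C=C leaves the aryl bromide and benzyl ethers intact (both would be at risk under Pd/H2), and the basic anhydrous medium keeps the dioxolane.

Step 9
Reactants: 13 the bromo bibenzyl acetal from step 8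
Product: 17 4-(benzyloxy)-3-(4-{2-[3,6-bis(benzyloxy)-2-hydroxyphenyl]ethyl}phenoxy)benzaldehyde, via the aryllithium 14 (not isolated), via the dimethyl arylboronate 15 (not isolated), via 3,6-bis(benzyloxy)-2-(2-{4-[2-(benzyloxy)-5-(1,3-dioxolan-2-yl)phenoxy]phenyl}ethyl)phenol 16 (not isolated)
Conditions: n-BuLi, THF, −78 °C; B(OMe)3, −78 °C → rt; aq. NaOH, 30% H2O2, 0 °C; Na2S2O3; then 2 M HCl, THF, rt
Reagents that add atoms: trimethyl borate, COB(OC)OC (boron carried in 15 only); hydrogen peroxide, OO; water, O
Why: Bromine–lithium exchange at −78 °C outruns metalation of the benzyl ethers, the small borate traps the hindered aryllithium, alkaline peroxide effects the boron-to-oxygen 1,2-aryl shift (borylation–oxidation), and acid hydrolyses the dioxolane only after excess peroxide is destroyed, which excludes Dakin oxidation.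

Step 10
Reactants: 17 the hydroxy aldehyde from step 9
Product: 18 4-(benzyloxy)-3-(4-{2-[3,6-bis(benzyloxy)-2-(methoxymethoxy)phenyl]ethyl}phenoxy)benzaldehyde
Conditions: MOMCl, iPr2NEt, CH2Cl2, 0 °C → reflux
Reagents that add atoms: chloromethyl methyl ether, COCCl
Why: O-alkylation of the hindered phenol with the small, reactive MOM chloride; the mask prevents any phenoxide from meeting the fluoronitroarene under the basic conditions of step 12 and is removable under acid.

Step 11
Reactants: 18 the MOM-protected aldehyde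
Product: 19 1,4-bis(benzyloxy)-2-(2-{4-[2-(benzyloxy)-5-ethenylphenoxy]phenyl}ethyl)-3-(methoxymethoxy)benzene
Conditions: Ph3PCH3Br, KOtBu, THF, 0 °C → rt
Reagents that add atoms: methyltriphenylphosphonium bromide, [Br-].C[P+](c1ccccc1)(c1ccccc1)c1ccccc1
Why: Wittig methylenation of a non-enolisable aromatic aldehyde; ethers and the MOM acetal are inert to the ylide.

Step 12
Reactants: 19 the styrene from step 11; 20 4-bromo-2-fluoro-1-nitrobenzene
Product: 22 1,4-bis(benzyloxy)-2-[2-(4-{2-(benzyloxy)-5-[2-(3-fluoro-4-nitrophenyl)ethyl]phenoxy}phenyl)ethyl]-3-(methoxymethoxy)benzene, via the B-(2-arylethyl)-9-borabicyclo[3.3.1]nonane 21 (not isolated)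
Conditions: 9-BBN, THF, 0 °C → rt; then 20, Pd(dppf)Cl2 (5 mol%), aq. K3PO4, THF/DMF, rt → 45 °C
Reagents that add atoms: 9-borabicyclo[3.3.1]nonane, B1C2CCCC1CCC2 (boron carried in 21 only)
Why: Anti-Markovnikov hydroboration of the styrene followed by B-alkyl Suzuki–Miyaura coupling; oxidative addition into the electron-poor C–Br bond is fast at mild temperature, the C–F bond is not touched by palladium, and the saturated bridge is formed directly, without a reduction step in the presence of the nitro group.

Step 13
Reactants: 22 the MOM-protected fluoronitro seco compound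
Product: 23 3,6-bis(benzyloxy)-2-[2-(4-{2-(benzyloxy)-5-[2-(3-fluoro-4-nitrophenyl)ethyl]phenoxy}phenyl)ethyl]phenol (seco phenol)
Conditions: HCl (3 M aq.), MeOH/THF, 45 °C
Reagents that add atoms: none
Why: Acid-catalysed cleavage of the aryl MOM acetal; under acid no phenoxide is formed next to the activated fluoride, and benzyl ethers, nitro group and C–F bond are stable.

Step 14
Reactants: 23 seco phenol
Product: 24 18-membered nitro macrocycle, tribenzyl ether (ring A O–C3 ring D ether closed; nitro on C4 of ring D)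
Conditions: Cs2CO3, degassed DMF, 0.002 M, slow addition of 23, rt → 45 °C, under Ar
Reagents that add atoms: none
Why: Cs2CO3 converts the single free phenol of 23 (ring A, between OBn and the ethano bridge) into a phenoxide that adds to the fluorine-bearing C3 of ring D to give a Meisenheimer adduct stabilised by the ortho nitro group, and loss of fluoride forms the aryl–oxygen bond (intramolecular SNAr, addition–elimination). The closest known reaction type is the macrocyclising cycloetherification of phenoxides onto ortho-fluoronitroarenes used for macrocyclic diaryl ethers, followed by removal of the nitro group. The 18-membered ring closes end-to-end by this attack at an sp2 carbon, and high dilution with slow addition should keep it ahead of intermolecular etherification; the para- and meta-linked arenes and two ethano bridges should leave the ring with little strain. No stereocentre is formed. The step needs chemoselectivity and ring closure over oligomerisation: the other three oxygens are benzylated, only C3 of ring D carries an activated leaving group, and the addition step of SNAr tolerates the two ortho substituents of the nucleophile far better than a copper- or palladium-mediated arylation would.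

Step 15
Reactants: 24 nitro macrocycle
Product: 25 amino macrocycle, tribenzyl ether (NH2 on C4 of ring D)
Conditions: Zn dust, AcOH/THF, rt
Reagents that add atoms: none
Why: Dissolving-metal reduction of the nitroarene to the aniline; unlike catalytic hydrogenation it leaves the three benzyl ethers in place.

Step 16
Reactants: 25 amino macrocycle
Product: 27 macrocyclic tribenzyl ether with unsubstituted ring D, via the arenediazonium chloride 26 (not isolated)
Conditions: NaNO2, 6 M HCl, THF/H2O, 0 °C; then 50% aq. H3PO2, Cu2O (cat.), 0 °C → rt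
Reagents that add atoms: sodium nitrite, [Na+].[O-]N=O (nitrogen carried in 26 only)
Why: Diazotisation followed by hydrodediazoniation with hypophosphorous acid (radical chain; H3PO2 in large excess is the hydrogen donor), which erases the activating group and restores the bare meta-phenylene ring.

Step 17
Reactants: 27 macrocyclic tribenzyl ether
Product: 28 macrocyclic hydroquinone–phenol (triol)
Conditions: H2 (1 atm), 10% Pd/C, EtOAc/MeOH, rt; filtered and concentrated under Ar
Reagents that add atoms: none
Why: Catalytic hydrogenolysis of the three benzyl ethers; the diaryl ethers and the saturated bridges are inert.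

Step 18
Reactants: 28 triol
Product: 29 marchantinquinone
Conditions: Ag2O, Na2SO4, Et2O/THF, rt, dark
Reagents that add atoms: none
Why: Mild two-electron oxidation of the para-hydroquinone of ring A to the 1,4-benzoquinone; the isolated phenol of ring C has no para or ortho hydroxyl partner and should not be oxidised by silver(I) oxide.

**Compound list**

1 | bromohydroquinone | Oc1ccc(O)c(Br)c1 | starting material
2 | 1,4-bis(benzyloxy)-2-bromobenzene | Brc1cc(OCc2ccccc2)ccc1OCc1ccccc1 | intermediate
3 | [2,5-bis(benzyloxy)-6-bromophenyl]lithium | [Li]c1c(Br)c(OCc2ccccc2)ccc1OCc1ccccc1 | intermediate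
4 | 3,6-bis(benzyloxy)-2-bromobenzaldehyde | O=Cc1c(Br)c(OCc2ccccc2)ccc1OCc1ccccc1 | intermediate
5 | [3,6-bis(benzyloxy)-2-bromophenyl]methanol | OCc1c(Br)c(OCc2ccccc2)ccc1OCc1ccccc1 | intermediate
6 | [3,6-bis(benzyloxy)-2-bromobenzyl]triphenylphosphonium bromide | [Br-].Brc1c(C[P+](c2ccccc2)(c2ccccc2)c2ccccc2)c(OCc2ccccc2)ccc1OCc1ccccc1 | intermediate
7 | 4-(benzyloxy)-3-hydroxybenzaldehyde | O=Cc1ccc(OCc2ccccc2)c(O)c1 | starting material
8 | 2-(benzyloxy)-5-(1,3-dioxolan-2-yl)phenol | Oc1cc(C2OCCO2)ccc1OCc1ccccc1 | intermediate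
9 | 4-fluorobenzaldehyde | O=Cc1ccc(F)cc1 | starting material
10 | 4-[2-(benzyloxy)-5-(1,3-dioxolan-2-yl)phenoxy]benzaldehyde | O=Cc1ccc(Oc2cc(C3OCCO3)ccc2OCc2ccccc2)cc1 | intermediate
11 | [3,6-bis(benzyloxy)-2-bromobenzylidene]triphenylphosphorane | Brc1c(C=P(c2ccccc2)(c2ccccc2)c2ccccc2)c(OCc2ccccc2)ccc1OCc1ccccc1 | intermediate
12 | stilbene acetal (E/Z mixture) | Brc1c(C=Cc2ccc(Oc3cc(C4OCCO4)ccc3OCc3ccccc3)cc2)c(OCc2ccccc2)ccc1OCc1ccccc1 | intermediate
13 | bromo bibenzyl acetal | Brc1c(CCc2ccc(Oc3cc(C4OCCO4)ccc3OCc3ccccc3)cc2)c(OCc2ccccc2)ccc1OCc1ccccc1 | intermediate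
14 | aryllithium from 13 | [Li]c1c(CCc2ccc(Oc3cc(C4OCCO4)ccc3OCc3ccccc3)cc2)c(OCc2ccccc2)ccc1OCc1ccccc1 | intermediate
15 | dimethyl arylboronate | COB(OC)c1c(CCc2ccc(Oc3cc(C4OCCO4)ccc3OCc3ccccc3)cc2)c(OCc2ccccc2)ccc1OCc1ccccc1 | intermediate
16 | phenol acetal | Oc1c(CCc2ccc(Oc3cc(C4OCCO4)ccc3OCc3ccccc3)cc2)c(OCc2ccccc2)ccc1OCc1ccccc1 | intermediate
17 | hydroxy aldehyde | Oc1c(CCc2ccc(Oc3cc(C=O)ccc3OCc3ccccc3)cc2)c(OCc2ccccc2)ccc1OCc1ccccc1 | intermediate
18 | MOM-protected aldehyde | COCOc1c(CCc2ccc(Oc3cc(C=O)ccc3OCc3ccccc3)cc2)c(OCc2ccccc2)ccc1OCc1ccccc1 | intermediate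
19 | MOM-protected styrene | COCOc1c(CCc2ccc(Oc3cc(C=C)ccc3OCc3ccccc3)cc2)c(OCc2ccccc2)ccc1OCc1ccccc1 | intermediate
20 | 4-bromo-2-fluoro-1-nitrobenzene | [O-][N+](=O)c1ccc(Br)cc1F | starting material
21 | B-(2-arylethyl)-9-BBN | COCOc1c(CCc2ccc(Oc3cc(CCB4C5CCCC4CCC5)ccc3OCc3ccccc3)cc2)c(OCc2ccccc2)ccc1OCc1ccccc1 | intermediate
22 | MOM-protected fluoronitro seco compound | COCOc1c(CCc2ccc(Oc3cc(CCc4ccc([N+](=O)[O-])c(F)c4)ccc3OCc3ccccc3)cc2)c(OCc2ccccc2)ccc1OCc1ccccc1 | intermediate
23 | seco phenol (key-step precursor) | Oc1c(CCc2ccc(Oc3cc(CCc4ccc([N+](=O)[O-])c(F)c4)ccc3OCc3ccccc3)cc2)c(OCc2ccccc2)ccc1OCc1ccccc1 | intermediate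
24 | 18-membered nitro macrocycle, tribenzyl ether | [O-][N+](=O)c1ccc2cc1Oc1c(OCc3ccccc3)ccc(OCc3ccccc3)c1CCc1ccc(cc1)Oc1cc(CC2)ccc1OCc1ccccc1 | intermediate
25 | amino macrocycle, tribenzyl ether | Nc1ccc2cc1Oc1c(OCc3ccccc3)ccc(OCc3ccccc3)c1CCc1ccc(cc1)Oc1cc(CC2)ccc1OCc1ccccc1 | intermediate
26 | macrocyclic arenediazonium chloride | [Cl-].N#[N+]c1ccc2cc1Oc1c(OCc3ccccc3)ccc(OCc3ccccc3)c1CCc1ccc(cc1)Oc1cc(CC2)ccc1OCc1ccccc1 | intermediate
27 | macrocyclic tribenzyl ether | c1ccc2cc1Oc1c(OCc3ccccc3)ccc(OCc3ccccc3)c1CCc1ccc(cc1)Oc1cc(CC2)ccc1OCc1ccccc1 | intermediate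
28 | macrocyclic hydroquinone–phenol | c1ccc2cc1Oc1c(O)ccc(O)c1CCc1ccc(cc1)Oc1cc(CC2)ccc1O | intermediate
29 | marchantinquinone | O=C1C=CC(=O)C2=C1CCc1ccc(cc1)Oc1cc(ccc1O)CCc1cccc(c1)O2 | target

**Summary**

Total step count: 18. Longest linear sequence: 16 steps (steps 1–4 and 7–18, from bromohydroquinone).

Steps most likely to fail:

1. Step 14 (macrocyclising SNAr). Intermolecular etherification may outrun closure of the 18-membered ring, and the hindered, electron-rich phenoxide may add slowly or be oxidised by electron transfer to the nitroarene. Fallback: close the ring at the C–D ethano bridge instead. It sets out from hydroxy aldehyde 17. Intermolecular SNAr with (3-fluoro-4-nitrophenyl)methanol (K2CO3, DMF) gives the diaryl ether benzylic alcohol F1. Appel bromination (CBr4, PPh3) gives the benzylic bromide F2, and PPh3 in toluene gives the phosphonium bromide F3. Under K2CO3/18-crown-6 in CH2Cl2 at high dilution, F3 forms the nitro-stabilised ylide F4, which undergoes intramolecular Wittig reaction with the ring C aldehyde to give the macrocyclic nitrostilbene F5. Diimide reduction (NBSH, Et3N) then returns to the route at 24.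

2. Step 12 (hydroboration/B-alkyl Suzuki coupling). The activated fluoride may be lost to hydroxide or phosphate in the aqueous basic medium, and the phenethylborane may undergo protodeboronation or β-hydride elimination. Fallback: a non-aqueous Wittig–diimide sequence that sets out from aldehyde 18. (3-Fluoro-4-nitrobenzyl)triphenylphosphonium bromide F6 is prepared from 4-(bromomethyl)-2-fluoro-1-nitrobenzene and PPh3. With K2CO3/18-crown-6 in CH2Cl2 it gives the ylide F7, which olefinates 18 to the nitrostilbene F8 (E/Z). Diimide reduction (NBSH, Et3N, rt) returns to the route at 22.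

3. Step 2 (ortho-lithiation/formylation). The ortho-bromoaryllithium may eliminate LiBr to an aryne before formylation, or metalation may be incomplete. Fallback: introduce the bromine last, so that lithium never sits next to it. It sets out from 2. Bromine–lithium exchange (n-BuLi, THF, −78 °C) gives [2,5-bis(benzyloxy)phenyl]lithium F9, and DMF gives 2,5-bis(benzyloxy)benzaldehyde F10. Lithium N,N,N′-trimethylethylenediamide adds to the formyl group to give the α-amino alkoxide F11. n-BuLi at −40 °C metalates the position between this group and the neighbouring benzyloxy group to give the ring-lithiated α-amino alkoxide F12. Quenching with 1,2-dibromotetrachloroethane and aqueous work-up returns to the route at 4.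

**Further compounds**

F1 | step 14 | diaryl ether benzylic alcohol from 17 and (3-fluoro-4-nitrophenyl)methanol | OCc1ccc([N+](=O)[O-])c(Oc2c(CCc3ccc(Oc4cc(C=O)ccc4OCc4ccccc4)cc3)c(OCc3ccccc3)ccc2OCc2ccccc2)c1
F2 | step 14 | corresponding benzylic bromide | BrCc1ccc([N+](=O)[O-])c(Oc2c(CCc3ccc(Oc4cc(C=O)ccc4OCc4ccccc4)cc3)c(OCc3ccccc3)ccc2OCc2ccccc2)c1
F3 | step 14 | corresponding benzyltriphenylphosphonium bromide | [Br-].c1ccccc1[P+](c1ccccc1)(c1ccccc1)Cc1ccc([N+](=O)[O-])c(Oc2c(CCc3ccc(Oc4cc(C=O)ccc4OCc4ccccc4)cc3)c(OCc3ccccc3)ccc2OCc2ccccc2)c1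
F4 | step 14 | nitro-stabilised ylide from F3 | c1ccccc1P(c1ccccc1)(c1ccccc1)=Cc1ccc([N+](=O)[O-])c(Oc2c(CCc3ccc(Oc4cc(C=O)ccc4OCc4ccccc4)cc3)c(OCc3ccccc3)ccc2OCc2ccccc2)c1
F5 | step 14 | macrocyclic nitrostilbene, tribenzyl ether (E/Z) | [O-][N+](=O)c1ccc2cc1Oc1c(OCc3ccccc3)ccc(OCc3ccccc3)c1CCc1ccc(cc1)Oc1cc(C=C2)ccc1OCc1ccccc1
F6 | step 12 | (3-fluoro-4-nitrobenzyl)triphenylphosphonium bromide | [Br-].[O-][N+](=O)c1ccc(C[P+](c2ccccc2)(c2ccccc2)c2ccccc2)cc1F
F7 | step 12 | (3-fluoro-4-nitrobenzylidene)triphenylphosphorane | [O-][N+](=O)c1ccc(C=P(c2ccccc2)(c2ccccc2)c2ccccc2)cc1F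
F8 | step 12 | MOM-protected fluoronitro stilbene (E/Z) | COCOc1c(CCc2ccc(Oc3cc(C=Cc4ccc([N+](=O)[O-])c(F)c4)ccc3OCc3ccccc3)cc2)c(OCc2ccccc2)ccc1OCc1ccccc1
F9 | step 2 | [2,5-bis(benzyloxy)phenyl]lithium | [Li]c1cc(OCc2ccccc2)ccc1OCc1ccccc1
F10 | step 2 | 2,5-bis(benzyloxy)benzaldehyde | O=Cc1cc(OCc2ccccc2)ccc1OCc1ccccc1
F11 | step 2 | lithium α-amino alkoxide of F10 | [Li]OC(N(C)CCN(C)C)c1cc(OCc2ccccc2)ccc1OCc1ccccc1
F12 | step 2 | ring-lithiated α-amino alkoxide | [Li]OC(N(C)CCN(C)C)c1c([Li])c(OCc2ccccc2)ccc1OCc1ccccc1
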